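**Plan**

- Ring A (the pentanoyl ring) is hexasubstituted with carbon and oxygen alternating: C1 pentanoyl, C2 OH, C3 CH3, C4 OH, C5 bridge CH2, C6 OH. This is the pattern a vinylketene–ynol ether benzannulation delivers, with O4 from a ketene carbonyl, O2 from a siloxyalkyne and O6 from an alkoxyacetylene.
- Retrosynthesis: the three O–benzyl bonds are cut first, then the C1–acyl bond (Houben–Hoesch), then the ring A bonds C4–C3, C2–C1 and C4–C5. This leads to 1-(triisopropylsiloxy)propyne and a 3-benzyloxy-4-(arylmethyl)cyclobutenone; the cyclobutenone is cut into an arylpropanoyl ketene and benzyl ethynyl ether, and the propanoic acid chain (bridge CH2, C5, C4) into aspidinol, formaldehyde and Meldrum's acid.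
- Forward: ring B is finished first (acylation and para-O-methylation of 2-methylphloroglucinol), a lactone ring brings in the bridge carbon, the cyclobutenone follows, and ring A is formed last and then acylated at its single free carbon.
- O6 is carried as a benzyl ether because an ethyl ether beside the hydrogen-bonded pentanoyl ketone could not be cleaved selectively next to the ring B methyl ether; one hydrogenolysis then frees all five phenols.
- The target has no stereocentre; the only stereocentre on the way (C4 of the cyclobutenone) is formed racemic and disappears when ring A aromatises.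

Key step: step 10

**Route**

Step 1
Reactants: 1 2-methylbenzene-1,3,5-triol (2-methylphloroglucinol); 2 butanoyl chloride
Product: 3 1-(2,4,6-trihydroxy-3-methylphenyl)butan-1-one
Conditions: AlCl3, CH2Cl2–MeNO2, 0 °C → rt; aq. HCl work-up
Reagents that add atoms: none
Why: Friedel–Crafts acylation; the two open ring positions of 1 are equivalent and the first acyl group deactivates the ring against a second one.

Step 2
Reactants: 3 1-(2,4,6-trihydroxy-3-methylphenyl)butan-1-one
Product: 4 1-(2,6-dihydroxy-4-methoxy-3-methylphenyl)butan-1-one (aspidinol)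
Conditions: Me2SO4 (1.05 equiv), K2CO3 (1.1 equiv), acetone, rt
Reagents that add atoms: dimethyl sulfate, COS(=O)(=O)OC
Why: Williamson O-methylation; the hydroxyl para to the ketone is the most acidic and, unlike the two beside the carbonyl, cannot be held in a hydrogen bond, so one equivalent of the hard electrophile should react there first.

Step 3
Reactants: 4 1-(2,6-dihydroxy-4-methoxy-3-methylphenyl)butan-1-one; 5 formaldehyde; 6 Meldrum's acid (2,2-dimethyl-1,3-dioxane-4,6-dione)
Product: 8 8-butanoyl-7-hydroxy-5-methoxy-6-methyl-3,4-dihydro-2H-chromen-2-one, via Meldrum's acid adduct 7 (not isolated)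
Conditions: Meldrum's acid (1.5 equiv), 37% aq. CH2O, pyridine, rt; then 4, rt → 90 °C
Reagents that add atoms: none
Why: Tandem Knoevenagel condensation–Michael addition–lactonisation–decarboxylation (three-component dihydrocoumarin synthesis); methylene Meldrum's acid alkylates the only free ring carbon of 4, the one neighbouring phenol opens the dioxanedione with loss of acetone, and the resulting acid loses CO2.

Step 4
Reactants: 8 8-butanoyl-7-hydroxy-5-methoxy-6-methyl-3,4-dihydro-2H-chromen-2-one; 9 benzyl alcohol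
Product: 11 benzyl 3-[2,4-bis(benzyloxy)-3-butanoyl-6-methoxy-5-methylphenyl]propanoate, via ring-opened benzyl ester 10 (not isolated)
Conditions: BnOH (3 equiv), BnBr (3 equiv), K2CO3, Bu4NI (cat.), DMF, 60 °C
Reagents that add atoms: benzyl bromide, BrCc1ccccc1
Why: Base-mediated alcoholysis of the aryl lactone followed by Williamson benzylation; benzyl alkoxide opens the phenyl-ester-type lactone to the more stable phenoxide, and both phenoxides are O-benzylated in the dipolar aprotic solvent, where K2CO3 does not enolise the ketone.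

Step 5
Reactants: 11 benzyl 3-[2,4-bis(benzyloxy)-3-butanoyl-6-methoxy-5-methylphenyl]propanoate
Product: 12 3-[2,4-bis(benzyloxy)-3-butanoyl-6-methoxy-5-methylphenyl]propanoic acid
Conditions: LiOH, THF–MeOH–H2O, 40 °C; then aq. HCl
Reagents that add atoms: lithium hydroxide, [Li+].[OH-]
Why: Ester saponification; the unhindered primary benzyl ester is hydrolysed while the aryl benzyl ethers and the doubly ortho-substituted aryl ketone are inert to hydroxide.

Step 6
Reactants: 9 benzyl alcohol; 13 trichloroethylene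
Product: 14 benzyl (E)-1,2-dichlorovinyl ether
Conditions: KH, THF, 0 °C; then Cl2C=CHCl, rt
Reagents that add atoms: none
Why: Addition of the potassium alkoxide to dichloroacetylene formed in situ from trichloroethylene (dichlorovinyl ether route to ynol ethers); anti addition should give the E isomer.

Step 7
Reactants: 14 benzyl (E)-1,2-dichlorovinyl ether
Product: 16 benzyl ethynyl ether, via lithium (benzyloxy)acetylide 15 (not isolated)
Conditions: n-BuLi (2.2 equiv), THF, −78 °C; then H2O, −78 °C; cold pentane extraction, dried and used as a cold solution the same day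
Reagents that add atoms: none
Why: Dehydrochlorination followed by chlorine–lithium exchange gives the lithium alkoxyacetylide, which is protonated and kept cold because benzyl alkynyl ethers rearrange sigmatropically on warming.

Step 8
Reactants: 12 3-[2,4-bis(benzyloxy)-3-butanoyl-6-methoxy-5-methylphenyl]propanoic acid; 16 benzyl ethynyl ether
Product: 19 rac-3-(benzyloxy)-4-{[2,4-bis(benzyloxy)-3-butanoyl-6-methoxy-5-methylphenyl]methyl}cyclobut-2-en-1-one, via acid chloride 17 (not isolated), via aldoketene 18 (not isolated)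
Conditions: (COCl)2, DMF (cat.), CH2Cl2, 0 °C → rt; evaporate; then 16 (3 equiv), Et3N (slow addition), CH2Cl2, 0 °C → rt
Reagents that add atoms: none
Why: Acid chloride formation, dehydrochlorination to the aldoketene and ketene–ynol ether (2+2) cycloaddition; the nucleophilic terminal carbon of 16 attacks the ketene carbonyl carbon, which places benzyloxy at C3 and the arylmethyl group at C4, and the new C4 stereocentre is formed racemic and removed in step 10.

Step 9
Reactants: 20 1-propynyllithium
Product: 22 triisopropyl(prop-1-yn-1-yloxy)silane, via lithium propynolate 21 (not isolated)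
Conditions: t-BuOOH, LiN(SiMe3)2, THF, −78 °C; then 20, −78 → 0 °C; then i-Pr3SiOTf, −78 °C
Reagents that add atoms: tert-butyl hydroperoxide, CC(C)(C)OO; triisopropylsilyl trifluoromethanesulfonate, CC(C)[Si](OS(=O)(=O)C(F)(F)F)(C(C)C)C(C)C
Why: Oxidation of the lithium acetylide by lithium tert-butyl peroxide gives the ynolate, and the bulky silyl triflate then reacts at oxygen (ynolate O-silylation) to give the siloxyalkyne.

Step 10
Reactants: 19 rac-3-(benzyloxy)-4-{[2,4-bis(benzyloxy)-3-butanoyl-6-methoxy-5-methylphenyl]methyl}cyclobut-2-en-1-one; 22 triisopropyl(prop-1-yn-1-yloxy)silane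
Product: 27 3-(benzyloxy)-2-{[2,4-bis(benzyloxy)-3-butanoyl-6-methoxy-5-methylphenyl]methyl}-6-methyl-5-[(triisopropylsilyl)oxy]phenol, via vinylketene 23 (not isolated), via vinylcyclobutenone 24 (not isolated), via dienylketene 25 (not isolated), via cyclohexadienone 26 (not isolated)
Conditions: 22 (2 equiv), toluene, 90 °C
Reagents that add atoms: none
Why: Danheiser benzannulation: 4π electrocyclic opening of 19, with the arylmethyl group turning outward, gives vinylketene 23, which adds (2+2) to 22 to give 24; 24 opens to dienylketene 25, which closes to cyclohexadienone 26 and enolises to phenol 27. The closest known reaction type is the annulation of 3-alkyl- and 3-siloxycyclobutenones with trialkylsiloxyalkynes to give resorcinol monosilyl ethers. Ring A is closed by a thermal disrotatory 6π electrocyclisation that forms C4–C5, after the cycloaddition has formed C4–C3 and C2–C1. No stereocentre is created in the product, and the racemic centres of 19, 24 and 26 all become sp2. The step needs regioselectivity in the ketene–alkyne cycloaddition; the siloxy group secures it by making the methyl-bearing carbon the nucleophile that attacks the ketene carbonyl carbon, so methyl lies between the new phenol and the siloxy carbon and only C1 stays unsubstituted. The excess of 22 and the crowded environment of the new phenol should suppress its esterification by unreacted ketene.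

Step 11
Reactants: 27 3-(benzyloxy)-2-{[2,4-bis(benzyloxy)-3-butanoyl-6-methoxy-5-methylphenyl]methyl}-6-methyl-5-[(triisopropylsilyl)oxy]phenol
Product: 28 5-(benzyloxy)-4-{[2,4-bis(benzyloxy)-3-butanoyl-6-methoxy-5-methylphenyl]methyl}-2-methylbenzene-1,3-diol
Conditions: Bu4NF, AcOH, THF, 0 °C
Reagents that add atoms: none
Why: Fluoride-mediated cleavage of the aryl silyl ether, buffered with AcOH so that the electron-rich resorcinol is not exposed to basic fluoride; benzyl ethers and the ketone are untouched.

Step 12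
Reactants: 28 5-(benzyloxy)-4-{[2,4-bis(benzyloxy)-3-butanoyl-6-methoxy-5-methylphenyl]methyl}-2-methylbenzene-1,3-diol; 29 pentanenitrile
Product: 31 1-[2-(benzyloxy)-3-{[2,4-bis(benzyloxy)-3-butanoyl-6-methoxy-5-methylphenyl]methyl}-4,6-dihydroxy-5-methylphenyl]pentan-1-one, via ketiminium chloride 30 (not isolated)
Conditions: ZnCl2 (0.5 equiv), HCl (g), Et2O, 0 °C; then H2O–dioxane, 80 °C
Reagents that add atoms: water, O
Why: Houben–Hoesch acylation; the protonated nitrile attacks the only unsubstituted aromatic carbon of the molecule, which is activated by two ortho oxygens and one para oxygen, and the ketiminium salt is hydrolysed to the ketone, while aryl benzyl ethers should tolerate HCl and ZnCl2 in ether at 0 °C.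

Step 13
Reactants: 31 1-[2-(benzyloxy)-3-{[2,4-bis(benzyloxy)-3-butanoyl-6-methoxy-5-methylphenyl]methyl}-4,6-dihydroxy-5-methylphenyl]pentan-1-one
Product: 32 1-{3-[(3-butanoyl-2,4-dihydroxy-6-methoxy-5-methylphenyl)methyl]-2,4,6-trihydroxy-5-methylphenyl}pentan-1-one (CNP0210501.0)
Conditions: H2 (1 atm), 10% Pd/C, EtOAc–MeOH, rt
Reagents that add atoms: none
Why: Catalytic hydrogenolysis of the three aryl benzyl ethers; the aryl methyl ether, the diarylmethane and the hydrogen-bonded aryl ketones should be stable under these conditions.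

**Compound list**

1 | 2-methylbenzene-1,3,5-triol (2-methylphloroglucinol) | Cc1c(O)cc(O)cc1O | starting material
2 | butanoyl chloride | CCCC(Cl)=O | starting material
3 | 1-(2,4,6-trihydroxy-3-methylphenyl)butan-1-one | CCCC(=O)c1c(O)cc(O)c(C)c1O | intermediate
4 | 1-(2,6-dihydroxy-4-methoxy-3-methylphenyl)butan-1-one (aspidinol) | CCCC(=O)c1c(O)cc(OC)c(C)c1O | intermediate
5 | formaldehyde | C=O | starting material
6 | Meldrum's acid (2,2-dimethyl-1,3-dioxane-4,6-dione) | CC1(C)OC(=O)CC(=O)O1 | starting material
7 | 5-[(3-butanoyl-2,4-dihydroxy-6-methoxy-5-methylphenyl)methyl]-2,2-dimethyl-1,3-dioxane-4,6-dione | CCCC(=O)c1c(O)c(C)c(OC)c(CC2C(=O)OC(C)(C)OC2=O)c1O | intermediate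
8 | 8-butanoyl-7-hydroxy-5-methoxy-6-methyl-3,4-dihydro-2H-chromen-2-one | CCCC(=O)c1c(O)c(C)c(OC)c2CCC(=O)Oc12 | intermediate
9 | benzyl alcohol | OCc1ccccc1 | starting material
10 | benzyl 3-(3-butanoyl-2,4-dihydroxy-6-methoxy-5-methylphenyl)propanoate | CCCC(=O)c1c(O)c(C)c(OC)c(CCC(=O)OCc2ccccc2)c1O | intermediate
11 | benzyl 3-[2,4-bis(benzyloxy)-3-butanoyl-6-methoxy-5-methylphenyl]propanoate | CCCC(=O)c1c(OCc2ccccc2)c(C)c(OC)c(CCC(=O)OCc2ccccc2)c1OCc1ccccc1 | intermediate
12 | 3-[2,4-bis(benzyloxy)-3-butanoyl-6-methoxy-5-methylphenyl]propanoic acid | CCCC(=O)c1c(OCc2ccccc2)c(C)c(OC)c(CCC(O)=O)c1OCc1ccccc1 | intermediate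
13 | trichloroethylene | ClC=C(Cl)Cl | starting material
14 | benzyl (E)-1,2-dichlorovinyl ether | Cl/C=C(/Cl)OCc1ccccc1 | intermediate
15 | lithium (benzyloxy)acetylide | [Li]C#COCc1ccccc1 | intermediate
16 | benzyl ethynyl ether | C#COCc1ccccc1 | intermediate
17 | 3-[2,4-bis(benzyloxy)-3-butanoyl-6-methoxy-5-methylphenyl]propanoyl chloride | CCCC(=O)c1c(OCc2ccccc2)c(C)c(OC)c(CCC(Cl)=O)c1OCc1ccccc1 | intermediate
18 | 3-[2,4-bis(benzyloxy)-3-butanoyl-6-methoxy-5-methylphenyl]prop-1-en-1-one (aldoketene) | CCCC(=O)c1c(OCc2ccccc2)c(C)c(OC)c(CC=C=O)c1OCc1ccccc1 | intermediate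
19 | rac-3-(benzyloxy)-4-{[2,4-bis(benzyloxy)-3-butanoyl-6-methoxy-5-methylphenyl]methyl}cyclobut-2-en-1-one | O=C1C=C(OCc2ccccc2)C1Cc1c(OCc2ccccc2)c(C(=O)CCC)c(OCc2ccccc2)c(C)c1OC | intermediate
20 | 1-propynyllithium | [Li]C#CC | starting material
21 | lithium prop-1-yn-1-olate | [Li+].CC#C[O-] | intermediate
22 | triisopropyl(prop-1-yn-1-yloxy)silane | CC#CO[Si](C(C)C)(C(C)C)C(C)C | intermediate
23 | (3Z)-3-(benzyloxy)-5-[2,4-bis(benzyloxy)-3-butanoyl-6-methoxy-5-methylphenyl]penta-1,3-dien-1-one | O=C=C/C(OCc1ccccc1)=C/Cc1c(OCc2ccccc2)c(C(=O)CCC)c(OCc2ccccc2)c(C)c1OC | intermediate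
24 | rac-4-{(1Z)-1-(benzyloxy)-3-[2,4-bis(benzyloxy)-3-butanoyl-6-methoxy-5-methylphenyl]prop-1-en-1-yl}-2-methyl-3-[(triisopropylsilyl)oxy]cyclobut-2-en-1-one | O=C1C(C)=C(O[Si](C(C)C)(C(C)C)C(C)C)C1/C(OCc1ccccc1)=C/Cc1c(OCc2ccccc2)c(C(=O)CCC)c(OCc2ccccc2)c(C)c1OC | intermediate
25 | (3E,5Z)-5-(benzyloxy)-7-[2,4-bis(benzyloxy)-3-butanoyl-6-methoxy-5-methylphenyl]-2-methyl-3-[(triisopropylsilyl)oxy]hepta-1,3,5-trien-1-one | O=C=C(C)/C(O[Si](C(C)C)(C(C)C)C(C)C)=C\C(OCc1ccccc1)=C\Cc1c(OCc2ccccc2)c(C(=O)CCC)c(OCc2ccccc2)c(C)c1OC | intermediate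
26 | rac-5-(benzyloxy)-6-{[2,4-bis(benzyloxy)-3-butanoyl-6-methoxy-5-methylphenyl]methyl}-2-methyl-3-[(triisopropylsilyl)oxy]cyclohexa-2,4-dien-1-one | O=C1C(C)=C(O[Si](C(C)C)(C(C)C)C(C)C)C=C(OCc2ccccc2)C1Cc1c(OCc2ccccc2)c(C(=O)CCC)c(OCc2ccccc2)c(C)c1OC | intermediate
27 | 3-(benzyloxy)-2-{[2,4-bis(benzyloxy)-3-butanoyl-6-methoxy-5-methylphenyl]methyl}-6-methyl-5-[(triisopropylsilyl)oxy]phenol | CCCC(=O)c1c(OCc2ccccc2)c(C)c(OC)c(Cc2c(O)c(C)c(O[Si](C(C)C)(C(C)C)C(C)C)cc2OCc2ccccc2)c1OCc1ccccc1 | intermediate
28 | 5-(benzyloxy)-4-{[2,4-bis(benzyloxy)-3-butanoyl-6-methoxy-5-methylphenyl]methyl}-2-methylbenzene-1,3-diol | CCCC(=O)c1c(OCc2ccccc2)c(C)c(OC)c(Cc2c(O)c(C)c(O)cc2OCc2ccccc2)c1OCc1ccccc1 | intermediate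
29 | pentanenitrile | CCCCC#N | starting material
30 | 1-[2-(benzyloxy)-3-{[2,4-bis(benzyloxy)-3-butanoyl-6-methoxy-5-methylphenyl]methyl}-4,6-dihydroxy-5-methylphenyl]pentan-1-iminium chloride | CCCCC(=[NH2+])c1c(O)c(C)c(O)c(Cc2c(OCc3ccccc3)c(C(=O)CCC)c(OCc3ccccc3)c(C)c2OC)c1OCc1ccccc1.[Cl-] | intermediate
31 | 1-[2-(benzyloxy)-3-{[2,4-bis(benzyloxy)-3-butanoyl-6-methoxy-5-methylphenyl]methyl}-4,6-dihydroxy-5-methylphenyl]pentan-1-one | CCCCC(=O)c1c(O)c(C)c(O)c(Cc2c(OCc3ccccc3)c(C(=O)CCC)c(OCc3ccccc3)c(C)c2OC)c1OCc1ccccc1 | intermediate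
32 | 1-{3-[(3-butanoyl-2,4-dihydroxy-6-methoxy-5-methylphenyl)methyl]-2,4,6-trihydroxy-5-methylphenyl}pentan-1-one | CCCCC(=O)c1c(O)c(C)c(O)c(Cc2c(O)c(C(=O)CCC)c(O)c(C)c2OC)c1O | target

**Count and risks**

Total step count: 13. Longest linear sequence: 10 steps (steps 1, 2, 3, 4, 5, 8, 10, 11, 12, 13).

Steps most likely to fail:

1. Step 10. The electrocyclic opening of a vinylogous-ester cyclobutenone may be slow at temperatures the siloxyalkyne tolerates, and the vinylketene may then be consumed by the product phenol or by itself and not by the alkyne. The fallback gives up building ring A and joins two finished rings by an ortho-quinone methide alkylation; it sets out from 1 and 4 and comes back at 32. Friedel–Crafts acylation of 1 with pentanoyl chloride and AlCl3 should give 1-(2,4,6-trihydroxy-3-methylphenyl)pentan-1-one F1. A Mannich reaction of 4 with aqueous CH2O and Me2NH at its only free ring carbon should give 1-{3-[(dimethylamino)methyl]-2,6-dihydroxy-4-methoxy-5-methylphenyl}butan-1-one F2. Heating F2 with F1 in dioxane should release the ring B ortho-quinone methide, which F1 captures at its one free carbon to give 32.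

2. Step 8. The terminal ynol ether 16 may be lost by sigmatropic rearrangement, hydrochlorination or oligomerisation before it intercepts the ketene, which then dimerises. The fallback replaces it by a C-silylated, storable ynol ether; it sets out from 14 and comes back at 19. The acetylide 15 made from 14 is quenched with Me3SiCl in place of water to give [(benzyloxy)ethynyl]trimethylsilane F3. Cycloaddition of F3 with ketene 18, generated from 12 as in step 8, should give rac-3-(benzyloxy)-4-{[2,4-bis(benzyloxy)-3-butanoyl-6-methoxy-5-methylphenyl]methyl}-2-(trimethylsilyl)cyclobut-2-en-1-one F4, with the same regiochemistry because the silicon-bearing carbon is the nucleophilic terminus. Protodesilylation of F4 with Bu4NF and AcOH in THF should then give 19.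

3. Step 12. C-acylation at the crowded ring A carbon may be slow enough for HCl and ZnCl2 to start cleaving benzyl ethers, with C-benzylation of ring A by the freed benzyl chloride, and the hindered ketiminium salt may resist hydrolysis. The fallback reverses the order of deprotection and acylation; it sets out from 28 and comes back at 32. Hydrogenolysis of 28 (H2, 10% Pd/C, EtOAc–MeOH) should give 1-{2,6-dihydroxy-4-methoxy-3-methyl-5-[(2,4,6-trihydroxy-3-methylphenyl)methyl]phenyl}butan-1-one F5. Friedel–Crafts acylation of F5 with pentanoyl chloride and AlCl3 in CH2Cl2–MeNO2 at its single free ring carbon should give 32 directly.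

**Further compounds**

F1 | step 10 | 1-(2,4,6-trihydroxy-3-methylphenyl)pentan-1-one | CCCCC(=O)c1c(O)cc(O)c(C)c1O
F2 | step 10 | 1-{3-[(dimethylamino)methyl]-2,6-dihydroxy-4-methoxy-5-methylphenyl}butan-1-one | CCCC(=O)c1c(O)c(C)c(OC)c(CN(C)C)c1O
F3 | step 8 | [(benzyloxy)ethynyl]trimethylsilane | C[Si](C)(C)C#COCc1ccccc1
F4 | step 8 | rac-3-(benzyloxy)-4-{[2,4-bis(benzyloxy)-3-butanoyl-6-methoxy-5-methylphenyl]methyl}-2-(trimethylsilyl)cyclobut-2-en-1-one | O=C1C([Si](C)(C)C)=C(OCc2ccccc2)C1Cc1c(OCc2ccccc2)c(C(=O)CCC)c(OCc2ccccc2)c(C)c1OC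
F5 | step 12 | 1-{2,6-dihydroxy-4-methoxy-3-methyl-5-[(2,4,6-trihydroxy-3-methylphenyl)methyl]phenyl}butan-1-one | CCCC(=O)c1c(O)c(C)c(OC)c(Cc2c(O)cc(O)c(C)c2O)c1O
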